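Readings and results were generated by integration on assumed constants; noise was put on by code.

Chain length has the unit monomers per chain, so I treated it as a division: [Q] over the concentration of chains.

all flasks: L 34 µM

|  | Z | D | remark | time |
|---|---|---|---|---|
| autumn | 7.4 mM | 4 mM | run made earlier |  |
| summer | 12 mM | 4 mM | run made earlier |  |
| elm | 20 mM | 4.00 mM |  | 8.0 d |
| larch | 6.0 mM | 4.00 mM |  | 8.0 d |

| autumn: time / d | autumn: Q / % | summer: time / d | summer: Q / % |
|---|---|---|---|
| 0.333 | 7.2 | 0.833 | 18.5 |
| 0.625 | 15.4 | 1.67 | 29.5 |
| 1.04 | 21.3 | 2.50 | 38.6 |
| 2.00 | 31.5 | 3.00 | 40.9 |
| 4.00 | 46.4 | 4.00 | 47.6 |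

(each reading ± 1 percentage point)

- the average divides the monomer in chains by the number of chains, living and dead together; two radicals that join make one chain
- the earlier runs do not show the number of chains; that part of a forecast is a guess

- which of the two ends with the longer chains by the average number of monomer units in a chain (living and dead chains, two that joined counted as one) ("neither" if they lie within 10%) (elm / larch / neither)
- average number of monomer units in a chain (living and dead chains, two that joined counted as one) at the end, elm
- average number of monomer units in a chain (living and dead chains, two that joined counted as one) at the end, larch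

The numerator could be read. At 4.00 d the autumn run stood at 46.4% and the summer run at 47.6%, a gap of 1.2 percentage points against a scatter of 1 point on each reading. So, with D and L as charged in these runs, I took the percentage as independent of the Z charged, and used the mean, 47.0%; this was an assumption, since elm and larch lie outside the span of Z in the two runs. Q was still rising in both runs, so this was a low value for 8.0 d.

The denominator had to be assumed. I supposed that each L splits into two radicals, that each radical begins a chain, that two which join make one chain (termination by combination), and that D begins none. Then each L spent leaves one chain once its radicals have joined, and the charge of L gives the chain ceiling, 34.0 µM. Dividing by it gave me floors, good only as far as these suppositions held: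

elm: 9.40 mM / 34.0 µM = 276

larch: 2.82 mM / 34.0 µM = 82.9

So I expected elm to end longer.

The forecast also said elm, but with 3.5 for elm and 1.3 for larch, because it judged that “D, at 4 mM, probably dominates”. My floors lay far above its numbers; I had assumed that D begins no chains.

The flask gave elm, with 566 for elm and 138 for larch, both above my floors.

    L → 2 G (k = 1.00 × 10⁻⁴ min⁻¹)
    Z + G → J + Q (k = 1.00 × 10⁵ L mol⁻¹ s⁻¹)
    Z + J → Q + J, rate k3*[J]*[Z] (k = 49000 L mol⁻¹ min⁻¹)
    2 J → E (k = 4.00 × 10⁶ L mol⁻¹ s⁻¹)
    D + Z → X (k = 0.0460 L mol⁻¹ min⁻¹)

The forecast and I parted on the chain count: it took about 2.5 to 4 mM, while E in elm stood at 0.0233 mM. In elm at 8.00 d, 31.6% of L was left, so the ceiling times the share spent gives 23.3 µM of chains. With Q at 65.8% of the Z charged, the length comes to 566.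

Larch read at 50 h had 74.1% of L left, so the ceiling gives 8.81 µM of chains, and Q at 33.3% of 6.0 mM gives a length of 227. The computed length was 227.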